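**Plan**
1. Retrosynthesis: the sugar on O‑7 and the two acetates on C5/C6 (from acetyl groups by Baeyer–Villiger oxidation) come off first. The carbocycle is then opened across C4a–C5 and C6–C7, a retro‑Diels–Alder after the C4a=C8a double bond is moved to C8=C8a. Then come the enol ether O–C7, the formyl carbon C7, the C8–O–aryl ether, the 4‑pyranone (1,3,5‑triketone) and the chromone (Claisen).
2. Enabling feature: C4a=C8a is the C3=C2 enol‑ether double bond of the 4‑pyranone ring. With a 1,2‑dioxyvinyl group on C8a it forms the diene C4a=C8a–C8=C7. The adduct returns to the pyranone by a 1,3‑hydrogen shift from C4a to C8, so the ring C4a–C5–C6–C7–C8–C8a is a Diels–Alder adduct.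
3. Forward order: chromone ring (step 1), monocyclic 4‑pyranone (step 3), ether link between the halves (step 4), dienol ether (steps 5–6), cyclohexane ring last (step 7), then acetyl → acetate and deprotection.
4. Stereochemistry: C7 from a removable α‑mannosyl auxiliary on the diene oxygen (face selection). C5/C6 trans from the (E)‑dienophile, and their relation to C7 from the endo/exo arrangement. C8 from protonation anti to O‑7. Baeyer–Villiger migration proceeds with retention.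

Key step: step 7

Assumption: facial induction by the sugar is taken to follow the exo‑anomeric model of 1‑(glycosyloxy)dienes (addition anti to the pyranose ring oxygen); the α‑mannoside enantiomer that leads to the (7S) series is chosen by trial.

**Step 1**
Reactants: 1 1‑(2,5‑dihydroxy‑4‑methoxyphenyl)ethan‑1‑one; 2 ethyl 3‑phenylpropanoate
Product: 4 6‑hydroxy‑7‑methoxy‑2‑(2‑phenylethyl)‑4H‑chromen‑4‑one, via aryl 1,3‑diketone 3 (not isolated)
Conditions: NaH (5 equiv), THF, reflux; then conc. HCl, MeOH, reflux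
Reagents that add atoms: none
Why: Claisen condensation of the ketone enolate (phenols present as phenoxides) with the ester gives the 1‑(2‑hydroxyaryl)‑1,3‑diketone, which cyclodehydrates in acid to the chromone; no stereocentre is formed.

**Step 2**
Reactants: 5 pentane‑2,4‑dione; 6 benzyl bromide
Product: 7 6‑phenylhexane‑2,4‑dione
Conditions: LDA (2.2 equiv), THF, 0 °C; 6, 0 °C → rt; AcOH quench
Reagents that add atoms: none
Why: The β‑diketone dianion is alkylated at its terminal, more basic carbanion (γ‑alkylation of a 1,3‑diketone dianion).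

**Step 3**
Reactants: 7 6‑phenylhexane‑2,4‑dione; 8 ethyl 2‑[(tert‑butyldimethylsilyl)oxy]acetate
Product: 10 2‑(hydroxymethyl)‑6‑(2‑phenylethyl)‑4H‑pyran‑4‑one, via silyloxy triketone 9 (not isolated)
Conditions: LDA (3.1 equiv), THF, −78 → 0 °C; 8, −78 → 0 °C; AcOH quench; crude in TFA/H2O (9:1), rt
Reagents that add atoms: none
Why: The dianion of 7 (central carbon and terminal methyl) is C‑acylated by the ester (Claisen acylation), and the 1,3,5‑triketone cyclodehydrates in acid to the 4‑pyranone while the primary silyl ether is cleaved.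

**Step 4**
Reactants: 10 2‑(hydroxymethyl)‑6‑(2‑phenylethyl)‑4H‑pyran‑4‑one; 4 6‑hydroxy‑7‑methoxy‑2‑(2‑phenylethyl)‑4H‑chromen‑4‑one
Product: 11 7‑methoxy‑6‑{[4‑oxo‑6‑(2‑phenylethyl)‑4H‑pyran‑2‑yl]methoxy}‑2‑(2‑phenylethyl)‑4H‑chromen‑4‑one
Conditions: PPh3, DIAD, THF, 0 °C → rt
Reagents that add atoms: none
Why: Mitsunobu etherification of a primary carbinol with a phenol of pKa about 10 joins the two halves under neutral conditions, so the base‑sensitive lateral CH2 groups are not touched.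

**Step 5**
Reactants: 11 aryloxymethyl pyranone (as above)
Product: 12 6‑{[(Z)‑2‑hydroxy‑1‑[4‑oxo‑6‑(2‑phenylethyl)‑4H‑pyran‑2‑yl]ethenyl]oxy}‑7‑methoxy‑2‑(2‑phenylethyl)‑4H‑chromen‑4‑one (hydroxymethylene form of the α‑aryloxy aldehyde)
Conditions: NaH (1.2 equiv), HCO2Et (5 equiv), EtOH (cat.), THF, 0 °C → rt; AcOH quench
Reagents that add atoms: ethyl formate, CCOC=O
Why: The ArO–CH2 group, vinylogous to the pyranone carbonyl and acidified by the aryloxy group, is the most acidic site; its anion undergoes Claisen formylation at the exocyclic carbon and the product is held as its stabilised enolate until the quench.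

**Step 6**
Reactants: 12 hydroxymethylene compound (as above); 13 2,3,4,6‑tetra‑O‑acetyl‑α‑(L or D)‑mannopyranosyl trichloroacetimidate, the enantiomer being chosen for the face required in step 7
Product: 14 6‑{[(Z)‑1‑[4‑oxo‑6‑(2‑phenylethyl)‑4H‑pyran‑2‑yl]‑2‑(2,3,4,6‑tetra‑O‑acetyl‑α‑mannopyranosyloxy)ethenyl]oxy}‑7‑methoxy‑2‑(2‑phenylethyl)‑4H‑chromen‑4‑one
Conditions: TMSOTf (0.1 equiv), 4 Å MS, CH2Cl2, −20 → 0 °C
Reagents that add atoms: none
Why: Schmidt glycosylation: the 2‑O‑acetyl group closes to an acetoxonium ion that the acidic enol oxygen opens trans, giving the α‑mannoside, and the push–pull enol ether is expected to settle as the (Z)‑isomer with the mannosyloxy group trans to the pyranone, the geometry the diene needs.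

**Step 7**
Reactants: 14 mannosyl dienol ether (as above); 15 (3E)‑hex‑3‑ene‑2,5‑dione
Product: 17 6‑{[(5R,6R,7S,8S)‑5,6‑diacetyl‑4‑oxo‑2‑(2‑phenylethyl)‑7‑(2,3,4,6‑tetra‑O‑acetyl‑α‑(L or D)‑mannopyranosyloxy)‑5,6,7,8‑tetrahydro‑4H‑chromen‑8‑yl]oxy}‑7‑methoxy‑2‑(2‑phenylethyl)‑4H‑chromen‑4‑one, via Diels–Alder adduct 16 (not isolated)
Conditions: 15 (3 equiv), BHT (cat.), toluene, 100 °C, sealed tube; then PPTS (5 mol %), CH2Cl2, 0 °C
Reagents that add atoms: none
Why: The s‑cis diene C4a=C8a–C8=C7 (both inside positions carry H) adds suprafacially to the electron‑poor (E)‑enedione in a thermal normal‑demand [4+2] cycloaddition that closes the six‑membered carbocycle by forming C4a–C5 and C6–C7 together, and acid then protonates the enol ether at C8 and removes H‑4a so that the 4‑pyranone is restored (1,3‑prototropy). The closest known reaction types are the Diels–Alder reactions of 2‑vinyl‑ and 2‑styrylchromones with maleimides followed by the same hydrogen shift, and the auxiliary‑controlled cycloadditions of 1‑(glycosyloxy)buta‑1,3‑dienes. C5 and C6 are trans because the (E)‑geometry of 15 is retained, and C7 is set by the mannosyl group, which in its exo‑anomeric conformation covers the diene face on the side of the pyranose ring oxygen so that 15 adds to the other face. The 5,7‑cis and 6,7‑trans relations follow from the transition state in which the acetyl group on C5 is endo under the flat pyranone (C8a) and the acetyl group on C6 is exo, away from the out‑of‑plane aryloxy group on C8 and the mannosyloxy group on C7. C8 is set in the prototropy by protonation of the C8=C8a enol ether anti to the neighbouring mannosyloxy group, which leaves the aryloxy group cis to O‑7. The step needs the carbon [4+2] mode to win over a hetero‑Diels–Alder addition of the enone to the enol ether and over 1,4‑elimination of the C7 oxygen; the conjugated s‑cis diene and the non‑basic, weakly acidic conditions are relied on for this.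

**Step 8**
Reactants: 17 diacetyl tetrahydrochromone (as above)
Product: 18 (5S,6R,7S,8S)‑8‑{[7‑methoxy‑4‑oxo‑2‑(2‑phenylethyl)‑4H‑chromen‑6‑yl]oxy}‑4‑oxo‑2‑(2‑phenylethyl)‑7‑(2,3,4,6‑tetra‑O‑acetyl‑α‑mannopyranosyloxy)‑5,6,7,8‑tetrahydro‑4H‑chromene‑5,6‑diyl diacetate
Conditions: mCPBA (5 equiv), NaHCO3, CH2Cl2, rt, dark
Reagents that add atoms: mCPBA (3‑chloroperoxybenzoic acid), OOC(=O)c1cccc(Cl)c1
Why: Double Baeyer–Villiger oxidation: in each methyl ketone the secondary ring carbon migrates in preference to methyl and with retention, so both acetyl groups become acetates without change at C5 and C6, while the pyranones and the glycoside are inert to buffered peracid.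

**Step 9**
Reactants: 18 hexaacetate (as above)
Product: 19 6‑{[(5S,6R,7S,8S)‑5,6‑dihydroxy‑7‑(α‑mannopyranosyloxy)‑4‑oxo‑2‑(2‑phenylethyl)‑5,6,7,8‑tetrahydro‑4H‑chromen‑8‑yl]oxy}‑7‑methoxy‑2‑(2‑phenylethyl)‑4H‑chromen‑4‑one
Conditions: NaOMe (0.2 equiv), MeOH, 0 °C; Amberlite IR‑120 (H+)
Reagents that add atoms: none
Why: Zemplén transesterification removes all six acetates with catalytic methoxide at 0 °C, conditions expected to be too mild to epimerise C8 or open the pyranone.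

**Step 10**
Reactants: 19 α‑mannoside (as above)
Product: 20 6‑{[(5S,6R,7S,8S)‑5,6,7‑trihydroxy‑4‑oxo‑2‑(2‑phenylethyl)‑5,6,7,8‑tetrahydro‑4H‑chromen‑8‑yl]oxy}‑7‑methoxy‑2‑(2‑phenylethyl)‑4H‑chromen‑4‑one
Conditions: a glycosidase that accepts the chosen α‑mannoside, NaOAc buffer pH 5.0 (Zn2+ if required), 10 % DMSO, 37 °C
Reagents that add atoms: none
Why: The exo‑glycosidase hydrolyses the glycosidic bond at the anomeric carbon near neutral pH, so the C7–O bond and the acid‑ and base‑sensitive triol are untouched (enzymatic removal of a sugar auxiliary).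

**Compound list**
1 | 1‑(2,5‑dihydroxy‑4‑methoxyphenyl)ethan‑1‑one | CC(=O)c1cc(O)c(OC)cc1O | starting material
2 | ethyl 3‑phenylpropanoate | CCOC(=O)CCc1ccccc1 | starting material
3 | 1‑(2,5‑dihydroxy‑4‑methoxyphenyl)‑5‑phenylpentane‑1,3‑dione | COc1cc(O)c(cc1O)C(=O)CC(=O)CCc1ccccc1 | intermediate
4 | 6‑hydroxy‑7‑methoxy‑2‑(2‑phenylethyl)‑4H‑chromen‑4‑one | COc1cc2oc(CCc3ccccc3)cc(=O)c2cc1O | intermediate
5 | pentane‑2,4‑dione | CC(=O)CC(C)=O | starting material
6 | benzyl bromide | BrCc1ccccc1 | starting material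
7 | 6‑phenylhexane‑2,4‑dione | CC(=O)CC(=O)CCc1ccccc1 | intermediate
8 | ethyl 2‑[(tert‑butyldimethylsilyl)oxy]acetate | CCOC(=O)CO[Si](C)(C)C(C)(C)C | starting material
9 | 1‑[(tert‑butyldimethylsilyl)oxy]‑8‑phenyloctane‑2,4,6‑trione | CC(C)(C)[Si](C)(C)OCC(=O)CC(=O)CC(=O)CCc1ccccc1 | intermediate
10 | 2‑(hydroxymethyl)‑6‑(2‑phenylethyl)‑4H‑pyran‑4‑one | OCc1cc(=O)cc(CCc2ccccc2)o1 | intermediate
11 | 7‑methoxy‑6‑{[4‑oxo‑6‑(2‑phenylethyl)‑4H‑pyran‑2‑yl]methoxy}‑2‑(2‑phenylethyl)‑4H‑chromen‑4‑one | COc1cc2oc(CCc3ccccc3)cc(=O)c2cc1OCc1cc(=O)cc(CCc2ccccc2)o1 | intermediate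
12 | 6‑{[(Z)‑2‑hydroxy‑1‑[4‑oxo‑6‑(2‑phenylethyl)‑4H‑pyran‑2‑yl]ethenyl]oxy}‑7‑methoxy‑2‑(2‑phenylethyl)‑4H‑chromen‑4‑one | COc1cc2oc(CCc3ccccc3)cc(=O)c2cc1O/C(=C\O)c1cc(=O)cc(CCc2ccccc2)o1 | intermediate
13 | 2,3,4,6‑tetra‑O‑acetyl‑α‑(L or D)‑mannopyranosyl trichloroacetimidate (one enantiomer; the sugar is drawn without its configuration here and in 14, 16–19, F6 and F7) | CC(=O)OCC1OC(OC(=N)C(Cl)(Cl)Cl)C(OC(C)=O)C(OC(C)=O)C1OC(C)=O | starting material
14 | (Z)‑dienol ether of 12 with a 2,3,4,6‑tetra‑O‑acetyl‑α‑mannopyranosyl group on the enol oxygen | COc1cc2oc(CCc3ccccc3)cc(=O)c2cc1O/C(=C\OC1OC(COC(C)=O)C(OC(C)=O)C(OC(C)=O)C1OC(C)=O)c1cc(=O)cc(CCc2ccccc2)o1 | intermediate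
15 | (3E)‑hex‑3‑ene‑2,5‑dione | CC(=O)/C=C/C(C)=O | starting material
16 | Diels–Alder adduct: 5,6‑diacetyl‑8‑aryloxy‑7‑(tetra‑O‑acetyl‑α‑mannosyloxy)‑2‑(2‑phenylethyl)‑4a,5,6,7‑tetrahydro‑4H‑chromen‑4‑one with the C8=C8a enol ether; C5‑acetyl cis to O‑7, C6‑acetyl trans to both, H‑4a cis to H‑7 | COc1cc2oc(CCc3ccccc3)cc(=O)c2cc1OC1=C2OC(CCc3ccccc3)=CC(=O)[C@@H]2[C@H](C(C)=O)[C@@H](C(C)=O)[C@@H]1OC1OC(COC(C)=O)C(OC(C)=O)C(OC(C)=O)C1OC(C)=O | intermediate
17 | 6‑{[(5R,6R,7S,8S)‑5,6‑diacetyl‑4‑oxo‑2‑(2‑phenylethyl)‑7‑(2,3,4,6‑tetra‑O‑acetyl‑α‑(L or D)‑mannopyranosyloxy)‑5,6,7,8‑tetrahydro‑4H‑chromen‑8‑yl]oxy}‑7‑methoxy‑2‑(2‑phenylethyl)‑4H‑chromen‑4‑one (5,6‑trans, 6,7‑trans, 7,8‑cis) | COc1cc2oc(CCc3ccccc3)cc(=O)c2cc1O[C@@H]1c2oc(CCc3ccccc3)cc(=O)c2[C@H](C(C)=O)[C@@H](C(C)=O)[C@@H]1OC1OC(COC(C)=O)C(OC(C)=O)C(OC(C)=O)C1OC(C)=O | intermediate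
18 | (5S,6R,7S,8S)‑5,6‑diacetate of the 7‑O‑(tetra‑O‑acetyl‑α‑mannopyranosyl) 8‑aryl ether | COc1cc2oc(CCc3ccccc3)cc(=O)c2cc1O[C@@H]1c2oc(CCc3ccccc3)cc(=O)c2[C@H](OC(C)=O)[C@@H](OC(C)=O)[C@@H]1OC1OC(COC(C)=O)C(OC(C)=O)C(OC(C)=O)C1OC(C)=O | intermediate
19 | 7‑O‑α‑mannopyranoside of the target, (5S,6R,7S,8S) | COc1cc2oc(CCc3ccccc3)cc(=O)c2cc1O[C@@H]1c2oc(CCc3ccccc3)cc(=O)c2[C@H](O)[C@@H](O)[C@@H]1OC1OC(CO)C(O)C(O)C1O | intermediate
20 | 6‑{[(5S,6R,7S,8S)‑5,6,7‑trihydroxy‑4‑oxo‑2‑(2‑phenylethyl)‑5,6,7,8‑tetrahydro‑4H‑chromen‑8‑yl]oxy}‑7‑methoxy‑2‑(2‑phenylethyl)‑4H‑chromen‑4‑one | COc1cc2oc(CCc3ccccc3)cc(=O)c2cc1O[C@@H]1c2oc(CCc3ccccc3)cc(=O)c2[C@H](O)[C@@H](O)[C@@H]1O | target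

**Step count**
Total: 10 steps. Longest linear sequence: 9 steps (5 → 7 → 10 → 11 → 12 → 14 → 17 → 18 → 19 → 20, steps 2–10); step 1 is the side branch.

**Steps most likely to fail**

Step 7. The push–pull diene may add too slowly. The enone may instead add across the enol ether in a hetero‑Diels–Alder reaction. Face or endo/exo discrimination may be poor, and the C7 oxygen may be lost by 1,4‑elimination during the prototropy. The fallback sets out from 12 and returns to the route at 20. Enol 12 is silylated (TBSCl, imidazole, DMF) to the smaller, more electron‑rich tert‑butyldimethylsilyl dienol ether F1. Cycloaddition with 15 at 10–12 kbar and room temperature, then PPTS, gives the racemic 5,6‑diacetyl 7‑silyl ether F2. Baeyer–Villiger oxidation as in step 8 gives the racemic 5,6‑diacetate 7‑silyl ether F3, and HF·pyridine gives the racemic 5,6‑di‑O‑acetyl 7‑alcohol F4. Lipase‑catalysed acetylation (Burkholderia cepacia lipase, vinyl acetate) resolves F4; the target‑series enantiomer is collected either as the remaining alcohol F4 or as the 5,6,7‑triacetate F5, and K2CO3/MeOH converts it into 20. The absolute configuration then comes from an enzymatic kinetic resolution instead of the auxiliary.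

Step 8. Migration of C6, which sits between two oxygenated carbons, may be slow. The 1,4‑diketone may condense with itself, the glycosyloxy group β to the C6 ketone may be eliminated, or the electron‑rich chromone ring may be hydroxylated. The fallback sets out from 14 (sugar enantiomer again chosen to give 7S) and returns at 19. The dienophile is changed to commercial (E)‑1,2‑bis(pinacolboryl)ethene (xylene, 130 °C, or high pressure; then PPTS), which gives the 5,6‑bis(pinacolboronate) F6 with the same relative configuration. Sodium perborate in THF/water oxidises both C–B bonds with retention to the 5,6‑diol tetra‑O‑acetylmannoside F7, and Zemplén methanolysis gives 19. No ketone is then present next to the C7 oxygen.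

Step 6. The weakly nucleophilic enol may be glycosylated on carbon or give an orthoester, or the enol ether may form with the wrong double‑bond geometry. The fallback sets out from 11 and returns at 14. Condensation of 11 with tert‑butoxybis(dimethylamino)methane (Bredereck's reagent, toluene, 80 °C) at the ArO–CH2 group gives the (dimethylamino)vinyl compound F8. Acid‑catalysed exchange (PPTS, toluene, removal of Me2NH) of the amino group for the anomeric hydroxyl of 2,3,4,6‑tetra‑O‑acetylmannopyranose, which is mainly the α‑hemiacetal, gives 14. The O–C7 bond is then made by addition–elimination at C7 instead of by substitution at the anomeric carbon.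

**Further compounds**
F1 | step 7 | 6‑{[(Z)‑2‑[(tert‑butyldimethylsilyl)oxy]‑1‑[4‑oxo‑6‑(2‑phenylethyl)‑4H‑pyran‑2‑yl]ethenyl]oxy}‑7‑methoxy‑2‑(2‑phenylethyl)‑4H‑chromen‑4‑one | COc1cc2oc(CCc3ccccc3)cc(=O)c2cc1O/C(=C\O[Si](C)(C)C(C)(C)C)c1cc(=O)cc(CCc2ccccc2)o1
F2 | step 7 | racemic 5,6‑diacetyl‑7‑[(tert‑butyldimethylsilyl)oxy] analogue of 17 (relative configuration as in 17; one enantiomer drawn) | COc1cc2oc(CCc3ccccc3)cc(=O)c2cc1O[C@@H]1c2oc(CCc3ccccc3)cc(=O)c2[C@H](C(C)=O)[C@@H](C(C)=O)[C@@H]1O[Si](C)(C)C(C)(C)C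
F3 | step 7 | racemic 5,6‑diacetate 7‑tert‑butyldimethylsilyl ether (relative configuration as in 18; one enantiomer drawn) | COc1cc2oc(CCc3ccccc3)cc(=O)c2cc1O[C@@H]1c2oc(CCc3ccccc3)cc(=O)c2[C@H](OC(C)=O)[C@@H](OC(C)=O)[C@@H]1O[Si](C)(C)C(C)(C)C
F4 | step 7 | 5,6‑di‑O‑acetyl 7‑alcohol, racemic before and (5S,6S,7S,8S) after resolution | COc1cc2oc(CCc3ccccc3)cc(=O)c2cc1O[C@@H]1c2oc(CCc3ccccc3)cc(=O)c2[C@H](OC(C)=O)[C@@H](OC(C)=O)[C@@H]1O
F5 | step 7 | (5S,6R,7S,8S)‑5,6,7‑triacetate of 20 | COc1cc2oc(CCc3ccccc3)cc(=O)c2cc1O[C@@H]1c2oc(CCc3ccccc3)cc(=O)c2[C@H](OC(C)=O)[C@@H](OC(C)=O)[C@@H]1OC(C)=O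
F6 | step 8 | 5,6‑bis(4,4,5,5‑tetramethyl‑1,3,2‑dioxaborolan‑2‑yl) analogue of 17 (same spatial arrangement) | COc1cc2oc(CCc3ccccc3)cc(=O)c2cc1O[C@@H]1c2oc(CCc3ccccc3)cc(=O)c2[C@H](B3OC(C)(C)C(C)(C)O3)[C@@H](B3OC(C)(C)C(C)(C)O3)[C@@H]1OC1OC(COC(C)=O)C(OC(C)=O)C(OC(C)=O)C1OC(C)=O
F7 | step 8 | (5S,6R,7S,8S)‑5,6‑diol 7‑O‑(2,3,4,6‑tetra‑O‑acetyl‑α‑mannopyranoside) | COc1cc2oc(CCc3ccccc3)cc(=O)c2cc1O[C@@H]1c2oc(CCc3ccccc3)cc(=O)c2[C@H](O)[C@@H](O)[C@@H]1OC1OC(COC(C)=O)C(OC(C)=O)C(OC(C)=O)C1OC(C)=O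
F8 | step 6 | 6‑{[(Z)‑2‑(dimethylamino)‑1‑[4‑oxo‑6‑(2‑phenylethyl)‑4H‑pyran‑2‑yl]ethenyl]oxy}‑7‑methoxy‑2‑(2‑phenylethyl)‑4H‑chromen‑4‑one | COc1cc2oc(CCc3ccccc3)cc(=O)c2cc1O/C(=C\N(C)C)c1cc(=O)cc(CCc2ccccc2)o1
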